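## Retrosynthetic overview

1. Target ⇒ three acetylations and one C22 desilylation of a tetracyclic triol; the C10 carbinol ⇒ radical (hydrogen-atom-transfer) hydration of the alkene left by a cation–olefin cyclisation.
2. Rings A and B (oxepane and cyclohexane of the acetoxy half) ⇒ one Lewis-acid epoxide-opening cascade of a 2,3:6,7-diepoxide ending on the C10=C11 alkene (C2–O–C7 and C6–C11 bonds), run on a substrate that already carries rings C and D.
3. That diepoxide ⇒ catalyst-controlled epoxidation of a farnesyl chain whose C10=C11 alkene is masked by an allylic sulfone on C12, then reductive desulfonylation; the C15 carbinol ⇒ methyl addition to a ring C ketone.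
4. Rings D and C (oxepane and cyclohexanone of the hydroxy half) ⇒ the first epoxide-opening cascade, ending on a regiodefined silyl enol ether (C18–O–C23 and C14–C19 bonds).
5. Cascade substrate ⇒ C12–C13 bond by conjugate addition of lithiated farnesyl sulfone to a diepoxy vinyl ketone from geranylacetone. The ethylene bridge is made first, in an open chain, and no bicyclic halves are ever coupled; ring order is D+C, then A+B.

Assumption: (2E,6E)-farnesyl bromide, (E)-geranylacetone and the L-fructose-derived enantiomer of the Shi ketone (1,2:4,5-di-O-isopropylidene-β-L-erythro-2,3-hexodiulo-2,6-pyranose) are bought. Locants C1–C24 are those of the squalene chain (methyls on C2, C6, C10, C15, C19, C23); C1–C12 becomes the acetoxy half (rings A/B), C13–C24 the hydroxy half (rings C/D). Target = 3S,6S,7S,10S,11S,14S,15R,18S,19S,22S.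

## Route

Step 1
Reactants: 1 (2E,6E)-farnesyl bromide
Product: 2 (2E,6E)-farnesyl phenyl sulfone
Conditions: PhSO2Na, DMF, rt
Reagents that add atoms: sodium benzenesulfinate, [Na+].[O-]S(=O)c1ccccc1
Why: SN2 S-alkylation of the sulfinate by the primary allylic bromide (allyl sulfone synthesis) leaves both E alkenes untouched and creates no stereocentre.

Step 2
Reactants: 3 (E)-geranylacetone
Product: 4 (5S,6S,9S)-5,6:9,10-diepoxy-6,10-dimethylundecan-2-one
Conditions: L-fructose-derived Shi ketone (0.6 equiv), KHSO5 (as 2KHSO5·KHSO4·K2SO4), K2CO3, Bu4NHSO4, MeCN–CH2(OMe)2–aq. Na2B4O7 buffer, 0 °C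
Reagents that add atoms: potassium peroxymonosulfate, [K+].[O-]S(=O)(=O)OO
Why: Shi asymmetric epoxidation, in which the chiral dioxirane attacks the same enantioface of both trisubstituted alkenes through the spiro transition state and so sets 5S,6S and 9S (the D-fructose ketone would give the R series), the unactivated methyl ketone of the substrate being a far poorer dioxirane precursor than the catalyst.

Step 3
Reactants: 4 (5S,6S,9S)-5,6:9,10-diepoxy-6,10-dimethylundecan-2-one
Product: 8 (6S,7S,10S)-6,7:10,11-diepoxy-7,11-dimethyldodec-1-en-3-one, via lithium enolate 5 (not isolated), via Mannich base 6 (not isolated), via trimethylammonium iodide 7 (not isolated)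
Conditions: LiN(iPr)2, THF, −78 °C; Me2N=CH2+ I−, −78 °C → rt; MeI, Et2O, rt; aq. NaHCO3, CH2Cl2
Reagents that add atoms: N,N-dimethylmethyleneiminium iodide (Eschenmoser's salt), C=[N+](C)C.[I-]
Why: Kinetic deprotonation at the methyl group, Mannich reaction with the iminium salt, exhaustive N-methylation and E1cB (Hofmann-type) elimination amount to an α-methylenation that gives the vinyl ketone without touching the epoxides or creating a stereocentre.

Step 4
Reactants: 2 (2E,6E)-farnesyl phenyl sulfone; 8 (6S,7S,10S)-6,7:10,11-diepoxy-7,11-dimethyldodec-1-en-3-one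
Product: 11 (6E,10E,14Z,18S,19S,22S)-15-(tert-butyldimethylsilyloxy)-18,19:22,23-diepoxy-2,6,10,19,23-pentamethyl-12-(phenylsulfonyl)tetracosa-2,6,10,14-tetraene (C12 epimers), via lithiated sulfone 9 (not isolated), via lithium enolate 10 (not isolated)
Conditions: n-BuLi, THF–HMPA, −78 °C; add 8; TBSOTf, −78 °C
Reagents that add atoms: tert-butyldimethylsilyl trifluoromethanesulfonate, CC(C)(C)[Si](C)(C)OS(=O)(=O)C(F)(F)F
Why: Michael addition of the sulfonyl-stabilised allyl anion through its α-carbon (the γ-carbon is fully substituted and HMPA favours 1,4-attack) forms the C12–C13 bond and a regiodefined C14 enolate that is O-silylated at once, fixing the enol double bond at C14=C15; C12 forms as an epimer mixture that is erased in step 8.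

Step 5
Reactants: 11 the (14Z)-silyl enol ether diepoxide
Product: 13 trans-fused oxepane–cyclohexanone (rings D and C closed by C18–O–C23 and C14–C19; C15 ketone; 22-OTBS; the 12-phenylsulfonyl triene chain equatorial on C14; C14, C18, C19, C22 as in the target; C12 epimers), via 14-epimeric crude ketone 12 (not isolated)
Conditions: TBSOTf (0.3 equiv), 2,6-di-tert-butyl-4-methylpyridine, CH2Cl2, −78 → −40 °C; then K2CO3, MeOH, rt
Reagents that add atoms: none
Why: Silyl-triflate-triggered epoxide-opening cascade (tandem oxa-/carbacyclisation ending in a Mukaiyama-type enol silane alkylation): O-silylation of the terminal epoxide, attack of the 18,19-epoxide oxygen on C23 and anti attack of C14 on C19 of the epoxonium ion through a chair transition state give the trans-fused bicycle with inversion at C19 and retention at C18 and C22, the enol silyl group is returned to triflate so that the net change is a silyl shift to O22, and basic equilibration places the C14 chain equatorial (14S).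

Step 6
Reactants: 13 the ring C/D ketone
Product: 14 tertiary alcohol (as 13 but C15 carries CH3 and OH; 15R, OH axial and cis to the C19 methyl, CH3 equatorial)
Conditions: MeLi, CeCl3, THF, −78 °C
Reagents that add atoms: methyllithium, [Li]C
Why: Organocerium 1,2-addition (Imamoto conditions), in which the weakly basic MeCeCl2 attacks the hindered ketone from the equatorial α-face because the axial path is blocked by the syn-axial C19 methyl, giving the axial alcohol 15R without enolisation or sulfone deprotonation.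

Step 7
Reactants: 14 the tertiary alcohol
Product: 15 diepoxide sulfone (as 14 with (3S)-2,3- and (6S,7S)-6,7-epoxides; 10E alkene intact)
Conditions: L-fructose-derived Shi ketone (0.6 equiv), KHSO5 (as 2KHSO5·KHSO4·K2SO4), K2CO3, Bu4NHSO4, MeCN–CH2(OMe)2–aq. Na2B4O7 buffer, 0 °C
Reagents that add atoms: potassium peroxymonosulfate, [K+].[O-]S(=O)(=O)OO
Why: Shi asymmetric epoxidation again sets 3S and 6S,7S by catalyst control on the two electron-rich distal alkenes, while the C10=C11 alkene is switched off by the electron-withdrawing allylic sulfone on C12.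

Step 8
Reactants: 15 the diepoxide sulfone
Product: 16 diepoxide (as 15 with CH2 at C12)
Conditions: PdCl2(dppp) (5 mol%), LiBHEt3, THF, 0 °C
Reagents that add atoms: none
Why: Palladium-catalysed reductive desulfonylation of the allylic sulfone (π-allyl palladium, hydride delivered to the less substituted terminus C12) removes the sulfone with retention of the 10E alkene and erases the C12 stereocentre, the trisubstituted epoxides surviving the short exposure at 0 °C.

Step 9
Reactants: 16 the diepoxide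
Product: 18 tetracyclic alkene diol (rings A and B closed by C2–O–C7 and C6–C11; exocyclic C10=CH2; 3-OH; 15-OH; 22-OTBS; C3, C6, C7, C11 as in the target), via bis-trimethylsilyl ether 17 (not isolated)
Conditions: TMSOTf (3 equiv), 2,6-di-tert-butyl-4-methylpyridine, CH2Cl2, −78 °C; then K2CO3, MeOH, rt
Reagents that add atoms: none
Why: Second epoxide-opening cascade (tandem oxa-/carbacyclisation ended by the trisubstituted alkene), in which the silylated 2,3-epoxide is opened at C2 by the 6,7-epoxide oxygen and the E alkene attacks C6 anti through a chair transition state (C6 inverted to the target configuration, C7 and C3 retained, C11 chain equatorial), the C10 cation losing a methyl proton to the hindered base; any ring-alkene isomer gives the same C10 radical in step 10, and methanolysis removes the two trimethylsilyl groups.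

Step 10
Reactants: 18 the tetracyclic alkene diol
Product: 20 triol (3-OH, 10-OH, 15-OH, 22-OTBS; 10S, C10–OH equatorial and CH3 axial), via C10 hydroperoxide 19 (not isolated)
Conditions: Co(acac)2 (20 mol%), PhSiH3, O2 (1 atm), iPrOH–CH2Cl2, rt; then PPh3
Reagents that add atoms: dioxygen, O=O
Why: Mukaiyama hydration (hydrogen atom transfer from a cobalt hydride to the alkene, then O2 capture), in which the tertiary C10 radical is trapped on its equatorial α-face because the axial face is shielded by the syn-axial C6 methyl, and the hydroperoxide is reduced by the phosphine.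

Step 11
Reactants: 20 the triol
Product: 21 3,10,15-triacetate 22-TBS ether
Conditions: Ac2O, DMAP, Et3N, PhMe, 70 °C
Reagents that add atoms: acetic anhydride, CC(=O)OC(C)=O
Why: DMAP-catalysed (Steglich-type) acylation under forcing conditions esterifies the secondary and both tertiary hydroxyls while O22 stays silylated, and no stereocentre is touched.

Step 12
Reactants: 21 the triacetate silyl ether
Product: 22 target, (3S,6S,7S,10S,11S,14S,15R,18S,19S,22S)-3,10,15-triacetoxy compound with free 22-OH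
Conditions: HF·pyridine, pyridine–THF, 0 °C → rt
Reagents that add atoms: none
Why: Fluoride-driven desilylation (Si–F bond formation) frees the hindered C22 hydroxyl, the secondary and tertiary acetates being inert to buffered HF.

## Compound list

1 | (2E,6E)-farnesyl bromide ((2E,6E)-1-bromo-3,7,11-trimethyldodeca-2,6,10-triene) | CC(C)=CCC/C(C)=C/CC/C(C)=C/CBr | starting material
2 | (2E,6E)-farnesyl phenyl sulfone | CC(C)=CCC/C(C)=C/CC/C(C)=C/CS(=O)(=O)c1ccccc1 | intermediate
3 | (E)-geranylacetone ((5E)-6,10-dimethylundeca-5,9-dien-2-one) | CC(C)=CCC/C(C)=C/CCC(C)=O | starting material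
4 | (5S,6S,9S)-5,6:9,10-diepoxy-6,10-dimethylundecan-2-one | CC1(C)O[C@H]1CC[C@]1(C)O[C@H]1CCC(C)=O | intermediate
5 | kinetic lithium enolate of 4 (C1=C2–OLi) | CC1(C)O[C@H]1CC[C@]1(C)O[C@H]1CCC(=C)O[Li] | intermediate
6 | (6S,7S,10S)-1-(dimethylamino)-6,7:10,11-diepoxy-7,11-dimethyldodecan-3-one | CC1(C)O[C@H]1CC[C@]1(C)O[C@H]1CCC(=O)CCN(C)C | intermediate
7 | N-methyl ammonium iodide of 6 | CC1(C)O[C@H]1CC[C@]1(C)O[C@H]1CCC(=O)CC[N+](C)(C)C.[I-] | intermediate
8 | (6S,7S,10S)-6,7:10,11-diepoxy-7,11-dimethyldodec-1-en-3-one | CC1(C)O[C@H]1CC[C@]1(C)O[C@H]1CCC(=O)C=C | intermediate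
9 | 1-lithio-(2E,6E)-farnesyl phenyl sulfone | CC(C)=CCC/C(C)=C/CC/C(C)=C/C([Li])S(=O)(=O)c1ccccc1 | intermediate
10 | lithium (14Z)-enolate of the Michael adduct (C14=C15–OLi; 12-phenylsulfonyl; 18S,19S,22S diepoxide; C12 epimers) | CC1(C)O[C@H]1CC[C@]1(C)O[C@H]1CC/C(O[Li])=C/CC(S(=O)(=O)c1ccccc1)/C=C(C)/CC/C=C(C)/CCC=C(C)C | intermediate
11 | (6E,10E,14Z,18S,19S,22S)-15-(tert-butyldimethylsilyloxy)-18,19:22,23-diepoxy-2,6,10,19,23-pentamethyl-12-(phenylsulfonyl)tetracosa-2,6,10,14-tetraene (C12 epimers) | CC1(C)O[C@H]1CC[C@]1(C)O[C@H]1CC/C(O[Si](C)(C)C(C)(C)C)=C/CC(S(=O)(=O)c1ccccc1)/C=C(C)/CC/C=C(C)/CCC=C(C)C | intermediate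
12 | ring C/D ketone as C14 epimer mixture (otherwise as 13) | CC(C)=CCC/C(C)=C/CC/C(C)=C/C(S(=O)(=O)c1ccccc1)CC1[C@]2(C)CC[C@H](O[Si](C)(C)C(C)(C)C)C(C)(C)O[C@H]2CCC1=O | intermediate
13 | ring C/D ketone: trans-fused oxepane–cyclohexanone (C14–C19 bond, C18–O–C23 ether, C15=O, 22-OTBS, equatorial C14 chain bearing 12-SO2Ph and the 2,6E,10E-triene; C12 epimers) | CC(C)=CCC/C(C)=C/CC/C(C)=C/C(S(=O)(=O)c1ccccc1)C[C@H]1[C@]2(C)CC[C@H](O[Si](C)(C)C(C)(C)C)C(C)(C)O[C@H]2CCC1=O | intermediate
14 | tertiary alcohol: 13 with C15(CH3)(OH), 15R (OH axial) | CC(C)=CCC/C(C)=C/CC/C(C)=C/C(S(=O)(=O)c1ccccc1)C[C@H]1[C@]2(C)CC[C@H](O[Si](C)(C)C(C)(C)C)C(C)(C)O[C@H]2CC[C@@]1(C)O | intermediate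
15 | diepoxide sulfone: 14 with (3S)-2,3- and (6S,7S)-6,7-epoxides | CC1(C)O[C@H]1CC[C@]1(C)O[C@H]1CC/C(C)=C/C(S(=O)(=O)c1ccccc1)C[C@H]1[C@]2(C)CC[C@H](O[Si](C)(C)C(C)(C)C)C(C)(C)O[C@H]2CC[C@@]1(C)O | intermediate
16 | diepoxide: 15 without the sulfonyl group (C12H2) | CC1(C)O[C@H]1CC[C@]1(C)O[C@H]1CC/C(C)=C/CC[C@H]1[C@]2(C)CC[C@H](O[Si](C)(C)C(C)(C)C)C(C)(C)O[C@H]2CC[C@@]1(C)O | intermediate
17 | 3,15-bis(trimethylsilyl) ether of 18 | C[Si](C)(C)O[C@H]1CC[C@]2(C)[C@H](CCC(=C)[C@H]2CC[C@H]2[C@]3(C)CC[C@H](O[Si](C)(C)C(C)(C)C)C(C)(C)O[C@H]3CC[C@@]2(C)O[Si](C)(C)C)OC1(C)C | intermediate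
18 | tetracyclic alkene diol (exocyclic C10=CH2, 3-OH, 15-OH, 22-OTBS) | O[C@H]1CC[C@]2(C)[C@H](CCC(=C)[C@H]2CC[C@H]2[C@]3(C)CC[C@H](O[Si](C)(C)C(C)(C)C)C(C)(C)O[C@H]3CC[C@@]2(C)O)OC1(C)C | intermediate
19 | C10 hydroperoxide (10S, OOH equatorial) | O[C@H]1CC[C@]2(C)[C@H](CC[C@](C)(OO)[C@H]2CC[C@H]2[C@]3(C)CC[C@H](O[Si](C)(C)C(C)(C)C)C(C)(C)O[C@H]3CC[C@@]2(C)O)OC1(C)C | intermediate
20 | triol (3-OH, 10-OH equatorial, 15-OH axial, 22-OTBS) | O[C@H]1CC[C@]2(C)[C@H](CC[C@](C)(O)[C@H]2CC[C@H]2[C@]3(C)CC[C@H](O[Si](C)(C)C(C)(C)C)C(C)(C)O[C@H]3CC[C@@]2(C)O)OC1(C)C | intermediate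
21 | 3,10,15-triacetate 22-TBS ether | CC(=O)O[C@H]1CC[C@]2(C)[C@H](CC[C@](C)(OC(C)=O)[C@H]2CC[C@H]2[C@]3(C)CC[C@H](O[Si](C)(C)C(C)(C)C)C(C)(C)O[C@H]3CC[C@@]2(C)OC(C)=O)OC1(C)C | intermediate
22 | CNP0169816.2 (3,10,15-triacetate with free 22-OH) | CC(=O)O[C@H]1CC[C@]2(C)[C@H](CC[C@](C)(OC(C)=O)[C@H]2CC[C@H]2[C@]3(C)CC[C@H](O)C(C)(C)O[C@H]3CC[C@@]2(C)OC(C)=O)OC1(C)C | target

## Step count and risks

Total steps: 12. Longest linear sequence: 11 (steps 2–12, from 3).

**Step 4 (sulfone Michael addition with enolate O-silylation).** The lithiated allylic sulfone may add 1,2 or through its γ-carbon, the vinyl ketone may oligomerise, or proton transfer may scramble the enolate before silylation. The fallback closes rings C and D before the fragments are joined; it sets out from 8 and returns at 13. Treating 8 with Me2S and TBSOTf (2,6-di-tert-butyl-4-methylpyridine, CH2Cl2, −78 °C) gives the β-dimethylsulfonio (Z)-silyl enol ether triflate F1. In the same flask F1 serves as the enol ether terminator of the TBSOTf-triggered epoxide cascade and gives the bicyclic sulfonium ketone triflate F2. DBU then expels Me2S (E1cB) to give the 14-methylene ketone F3. Lithiated sulfone 9 adds 1,4 to this hindered exocyclic enone (THF–HMPA, −78 °C) to give the lithium enolate F4; protonation and K2CO3/MeOH equilibration of C14 deliver 13.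

**Step 9 (second cascade).** The in situ silylated tertiary C15 oxygen may capture the C10 cation (seven-membered cyclic ether) or be ionised by the Lewis acid, and the weak alkene terminator leaves little margin. The fallback masks that oxygen as an ester first; it sets out from 16 and returns at 18. Acetylation of 16 (Ac2O, DMAP, Et3N, 40 °C) gives the 15-O-acetate F5. The cascade (TMSOTf, 2,6-di-tert-butyl-4-methylpyridine, CH2Cl2, −78 °C) then gives the 3-O-trimethylsilyl ether F6, which citric acid in MeOH converts to the alkene alcohol acetate F7. LiAlH4 (THF, 0 °C) removes the tertiary acetate to give 18.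

**Step 10 (radical hydration).** Facial selectivity of O2 capture at C10 may be modest. The fallback replaces the radical step by an ionic two-step sequence with known equatorial preference; it sets out from 18 and returns at 20. mCPBA (NaHCO3, CH2Cl2, 0 °C) attacks the exocyclic alkene from the equatorial α-face, away from the axial C6 methyl, to give the spiro-epoxide F8. LiAlH4 (THF, 0 °C → rt) opens it at the CH2 terminus to give 20.

## Further compounds

F1 | step 4 | β-dimethylsulfonio (Z)-tert-butyldimethylsilyl enol ether triflate from 8 | CC1(C)O[C@H]1CC[C@]1(C)O[C@H]1CC/C(O[Si](C)(C)C(C)(C)C)=C/C[S+](C)C.[O-]S(=O)(=O)C(F)(F)F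
F2 | step 4 | ring C/D ketone carrying CH2–S+Me2 on C14 (22-OTBS), triflate salt | C[S+](C)C[C@H]1[C@]2(C)CC[C@H](O[Si](C)(C)C(C)(C)C)C(C)(C)O[C@H]2CCC1=O.[O-]S(=O)(=O)C(F)(F)F
F3 | step 4 | 14-methylene ring C/D ketone (22-OTBS) | C=C1[C@]2(C)CC[C@H](O[Si](C)(C)C(C)(C)C)C(C)(C)O[C@H]2CCC1=O
F4 | step 4 | lithium enolate of 13 (C14=C15–OLi; C12 epimers) | CC(C)=CCC/C(C)=C/CC/C(C)=C/C(S(=O)(=O)c1ccccc1)CC=1[C@]2(C)CC[C@H](O[Si](C)(C)C(C)(C)C)C(C)(C)O[C@H]2CCC=1O[Li]
F5 | step 9 | 15-O-acetate of 16 | CC1(C)O[C@H]1CC[C@]1(C)O[C@H]1CC/C(C)=C/CC[C@H]1[C@]2(C)CC[C@H](O[Si](C)(C)C(C)(C)C)C(C)(C)O[C@H]2CC[C@@]1(C)OC(C)=O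
F6 | step 9 | 3-O-trimethylsilyl ether of F7 | C[Si](C)(C)O[C@H]1CC[C@]2(C)[C@H](CCC(=C)[C@H]2CC[C@H]2[C@]3(C)CC[C@H](O[Si](C)(C)C(C)(C)C)C(C)(C)O[C@H]3CC[C@@]2(C)OC(C)=O)OC1(C)C
F7 | step 9 | 15-O-acetate of 18 | O[C@H]1CC[C@]2(C)[C@H](CCC(=C)[C@H]2CC[C@H]2[C@]3(C)CC[C@H](O[Si](C)(C)C(C)(C)C)C(C)(C)O[C@H]3CC[C@@]2(C)OC(C)=O)OC1(C)C
F8 | step 10 | C10 spiro-epoxide of 18 (epoxide oxygen equatorial, CH2 axial) | O[C@H]1CC[C@]2(C)[C@H](CC[C@]3(OC3)[C@H]2CC[C@H]2[C@]3(C)CC[C@H](O[Si](C)(C)C(C)(C)C)C(C)(C)O[C@H]3CC[C@@]2(C)O)OC1(C)C
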